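**Retrosynthetic overview**

1. The target is reached from dienol silane 19 by late functional-group steps: catalyst-controlled hydroxymethylation at C6, O-formylation, desilylation and oxidation of the side-chain CH2OH to CO2H.
2. Key disconnection: the C4–C5 σ-bond of the cyclohexenone, opened in the retro-6π sense to a 3-oxido-1,3,5-triene. The triene arises in the same flask from vinyllithium and cyclobutenone 15 (1,2-addition, then 4π opening of the temporary four-membered ring).
3. Enabling feature: the cyclohex-2-enone ring itself (C1 carbonyl, C2=C3 alkene, C4 and C5 both unsubstituted CH2). Its α′-enolate is a 2-oxidocyclohexa-1,3-diene, which is exactly the electrocyclisation product of such a triene with two CH2 termini.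
4. Cyclobutenone 15 comes from internal alkyne 13 and dichloroketene. Alkyne 13 comes from terminal alkyne 7 and crotyl phosphate 9 (Cu-catalysed SN2′, sets the methyl-bearing centre). Alkyne 7 comes from dimedone enol ether 1 and silylacetylene 2 (Cu-catalysed conjugate methylation sets the quaternary centre).
5. Ring order: trimethylcyclohexane (present from 1), then cyclobutenone (steps 8–9, temporary), then cyclohexenone (step 10).

Key step: step 10

Remark: the cyclohexenone ring is numbered C1 (carbonyl), C2 (side-chain carbon), C3 (carbon bearing the trimethylcyclohexyl group), C4, C5, C6 (carbon bearing the oxygenated methylene); in steps 2, 5 and 11 the antipode of the chiral ligand is taken to be the one that gives the configuration drawn.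

**Route**

Step 1
Reactants: 1 3-ethoxy-5,5-dimethylcyclohex-2-en-1-one; 2 ethynyltrimethylsilane
Product: 4 5,5-dimethyl-3-[(trimethylsilyl)ethynyl]cyclohex-2-en-1-one, via lithium carbinolate adduct 3 (not isolated)
Conditions: 2, n-BuLi, THF, −78 °C; add 1, −78 → 0 °C; then 2 M aq. HCl, 23 °C
Reagents that add atoms: water, O
Why: Stork–Danheiser transposition, in which 1,2-addition of the lithium acetylide to the vinylogous ester and acid-promoted hydrolysis/dehydration give the enynone without forming a stereocentre.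

Step 2
Reactants: 4 5,5-dimethyl-3-[(trimethylsilyl)ethynyl]cyclohex-2-en-1-one
Product: 5 (3R)-3,5,5-trimethyl-3-[(trimethylsilyl)ethynyl]cyclohexan-1-one
Conditions: MeMgBr, Cu(OTf)2 (3 mol%), (R)-3-(1-hydroxy-3,3-dimethylbutan-2-yl)-1-mesityl-4,5-dihydroimidazolium hexafluorophosphate (NHC precursor, 4 mol%), Et2O, −30 → 0 °C; aq. NH4Cl
Reagents that add atoms: methylmagnesium bromide, C[Mg]Br
Why: Copper-catalysed asymmetric conjugate addition of a Grignard reagent to a β-alkynyl cyclic enone is a known 1,4-selective route to alkynyl-bearing quaternary centres, and the chiral NHC–copper catalyst selects the enone face and so sets the quaternary centre.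

Step 3
Reactants: 5 (3R)-3,5,5-trimethyl-3-[(trimethylsilyl)ethynyl]cyclohexan-1-one
Product: 7 (1S)-1-ethynyl-1,3,3-trimethylcyclohexane, via hydrazone 6 (not isolated)
Conditions: N2H4·H2O, KOH, diethylene glycol, N2, 130 → 200 °C
Reagents that add atoms: none
Why: Wolff–Kishner reduction (Huang–Minlon procedure) removes the unhindered ring carbonyl while hot hydroxide cleaves the C(sp)–Si bond in the same pot, and the quaternary centre cannot epimerise (the descriptor changes from R to S only because the ring priorities change).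

Step 4
Reactants: 8 (2Z)-but-2-en-1-ol
Product: 9 (2Z)-but-2-en-1-yl diethyl phosphate
Conditions: ClP(O)(OEt)2, pyridine, DMAP (cat.), CH2Cl2, 0 → 23 °C
Reagents that add atoms: diethyl chlorophosphate, CCOP(=O)(Cl)OCC
Why: Standard O-phosphorylation of a primary allylic alcohol, with the Z geometry retained.

Step 5
Reactants: 7 (1S)-1-ethynyl-1,3,3-trimethylcyclohexane; 9 (2Z)-but-2-en-1-yl diethyl phosphate
Product: 10 (1S)-1,3,3-trimethyl-1-[(3S)-3-methylpent-4-en-1-yn-1-yl]cyclohexane
Conditions: CuCl (10 mol%), chiral N-(2-hydroxyaryl)-4,5-diphenylimidazolinium chloride (NHC precursor, 10 mol%), LiOt-Bu (1.5 equiv), THF, 25 °C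
Reagents that add atoms: none
Why: Copper-catalysed enantioselective SN2′ allylic alkylation of a terminal alkyne with a (Z)-allylic phosphate forms the C(sp)–C(sp3) bond at the γ-carbon, and the chiral NHC–copper acetylide sets the new propargylic centre independently of the remote quaternary centre.

Step 6
Reactants: 10 (1S)-1,3,3-trimethyl-1-[(3S)-3-methylpent-4-en-1-yn-1-yl]cyclohexane
Product: 12 (2R)-2-methyl-4-[(1S)-1,3,3-trimethylcyclohexyl]but-3-yn-1-ol, via ozonide 11 (not isolated)
Conditions: O3 (1.0 equiv, indicator-dye end point), CH2Cl2, −78 °C; then NaBH4, MeOH, −78 → 0 °C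
Reagents that add atoms: ozone, [O-][O+]=O
Why: Ozonolysis is much faster at the monosubstituted alkene than at the hindered dialkyl alkyne, and in-flask borohydride reduction of the ozonide gives the alcohol without letting the epimerisable α-alkynyl aldehyde accumulate.

Step 7
Reactants: 12 (2R)-2-methyl-4-[(1S)-1,3,3-trimethylcyclohexyl]but-3-yn-1-ol
Product: 13 tert-butyl(dimethyl){[(2R)-2-methyl-4-[(1S)-1,3,3-trimethylcyclohexyl]but-3-yn-1-yl]oxy}silane
Conditions: t-BuMe2SiCl, imidazole, DMF, 23 °C
Reagents that add atoms: tert-butyldimethylsilyl chloride, CC(C)(C)[Si](C)(C)Cl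
Why: Routine silylation of a primary alcohol gives an ether that should tolerate the ketene, zinc, organolithium and Lewis-acid steps that follow.

Step 8
Reactants: 13 tert-butyl(dimethyl){[(2R)-2-methyl-4-[(1S)-1,3,3-trimethylcyclohexyl]but-3-yn-1-yl]oxy}silane
Product: 14 2-[(2R)-1-{[tert-butyl(dimethyl)silyl]oxy}propan-2-yl]-4,4-dichloro-3-[(1S)-1,3,3-trimethylcyclohexyl]cyclobut-2-en-1-one
Conditions: Cl3CCOCl (slow addition), activated Zn dust, POCl3, Et2O, 35 °C
Reagents that add atoms: trichloroacetyl chloride, ClC(=O)C(Cl)(Cl)Cl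
Why: In this dichloroketene–alkyne [2+2] cycloaddition the ketene carbonyl carbon should bond to the less hindered, inductively deactivated sec-alkyl alkyne carbon and the CCl2 carbon to the tert-alkyl-bearing carbon that better supports positive charge, as it does with terminal tert-alkyl acetylenes.

Step 9
Reactants: 14 2-[(2R)-1-{[tert-butyl(dimethyl)silyl]oxy}propan-2-yl]-4,4-dichloro-3-[(1S)-1,3,3-trimethylcyclohexyl]cyclobut-2-en-1-one
Product: 15 2-[(2R)-1-{[tert-butyl(dimethyl)silyl]oxy}propan-2-yl]-3-[(1S)-1,3,3-trimethylcyclohexyl]cyclobut-2-en-1-one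
Conditions: Zn dust, AcOH, TMEDA, EtOH, 0 → 23 °C
Reagents that add atoms: none
Why: Zinc reduction of the α,α-dichloro ketone through its zinc enolate is the standard way to convert 4,4-dichlorocyclobutenones into cyclobutenones with a ring CH2 group.

Step 10
Reactants: 15 2-[(2R)-1-{[tert-butyl(dimethyl)silyl]oxy}propan-2-yl]-3-[(1S)-1,3,3-trimethylcyclohexyl]cyclobut-2-en-1-one
Product: 19 tert-butyl(dimethyl){[(2R)-2-{6-[(trimethylsilyl)oxy]-2-[(1S)-1,3,3-trimethylcyclohexyl]cyclohexa-1,5-dien-1-yl}propyl]oxy}silane, via lithium vinylcyclobutenolate 16 (not isolated), via lithium trienolate 17 (not isolated), via lithium cyclohexadienolate 18 (not isolated)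
Conditions: tributyl(vinyl)stannane, n-BuLi, THF, −78 → 0 °C (gives vinyllithium); add 15, −78 → 23 °C (50 °C if closure is incomplete); then Me3SiCl, Et3N, −78 → 0 °C; non-aqueous work-up
Reagents that add atoms: vinyllithium, [Li]C=C; chlorotrimethylsilane, C[Si](C)(C)Cl
Why: Vinyllithium adds 1,2 to the strained cyclobutenone carbonyl (1,4-addition is blocked by the fully substituted C3) to give alkoxide 16, whose oxyanion lowers the barrier to conrotatory 4π ring opening; the strongly donating O– rotates outward, which forces the vinyl group inward and places it cis to C3 in trienolate 17, the only geometry that can cyclise. Thermal disrotatory 6π electrocyclisation of 17 then joins its two CH2 termini, forming the C4–C5 bond and closing the six-membered ring as the cross-conjugated dienolate 18 (a direct anionic 1,3-shift of C4 in 16 would give the same enolate), which Me3SiCl traps on oxygen. The closest known reaction type is the addition of alkenyllithium reagents to cyclobutenones followed by anion-accelerated ring opening and hexatriene electrocyclisation to cyclohex-2-enones. Ring closed: the six-membered carbocycle, by 6π electrocyclisation after 4π opening of the temporary cyclobutene. No stereocentre is created because both bond-forming carbons are CH2 groups, the two existing centres carry no hydrogen acidic enough for the intermediates to remove, and C6 is delivered as an sp2 enol-silane carbon for step 11. The selectivities needed are 1,2-addition (secured by the quaternary group on C3), inward rotation of the vinyl group (secured by the oxido substituent) and a single enolate regioisomer (the pericyclic path can only give the C6=C1 enolate).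

Step 11
Reactants: 19 tert-butyl(dimethyl){[(2R)-2-{6-[(trimethylsilyl)oxy]-2-[(1S)-1,3,3-trimethylcyclohexyl]cyclohexa-1,5-dien-1-yl}propyl]oxy}silane
Product: 20 (6S)-2-[(2R)-1-{[tert-butyl(dimethyl)silyl]oxy}propan-2-yl]-6-(hydroxymethyl)-3-[(1S)-1,3,3-trimethylcyclohexyl]cyclohex-2-en-1-one
Conditions: aq. HCHO (37%), Sc(OTf)3 (10 mol%), chiral 6,6′-bis(1-hydroxy-2,2-dimethylpropyl)-2,2′-bipyridine (12 mol%, enantiomer chosen for the 6S centre of 20), DME/H2O (9:1), −20 °C
Reagents that add atoms: formaldehyde, C=O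
Why: In this catalytic asymmetric Mukaiyama-type hydroxymethylation of a silicon enolate the chiral scandium–bipyridine complex activates formaldehyde and dictates which face of C6, the only nucleophilic carbon of the cross-conjugated dienol silane, is attacked, so the 6S centre is set under catalyst control.

Step 12
Reactants: 20 (6S)-2-[(2R)-1-{[tert-butyl(dimethyl)silyl]oxy}propan-2-yl]-6-(hydroxymethyl)-3-[(1S)-1,3,3-trimethylcyclohexyl]cyclohex-2-en-1-one
Product: 21 {(1S)-3-[(2R)-1-{[tert-butyl(dimethyl)silyl]oxy}propan-2-yl]-2-oxo-4-[(1S)-1,3,3-trimethylcyclohexyl]cyclohex-3-en-1-yl}methyl formate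
Conditions: HCO2H/Ac2O (premixed at 55 °C, then cooled), pyridine, CH2Cl2, −20 → 0 °C
Reagents that add atoms: acetic formic anhydride, CC(=O)OC=O
Why: Formyl transfer from the mixed anhydride to the primary alcohol is fast at low temperature, where the weak base should not trigger β-elimination or epimerisation at C6.

Step 13
Reactants: 21 {(1S)-3-[(2R)-1-{[tert-butyl(dimethyl)silyl]oxy}propan-2-yl]-2-oxo-4-[(1S)-1,3,3-trimethylcyclohexyl]cyclohex-3-en-1-yl}methyl formate
Product: 22 {(1S)-3-[(2R)-1-hydroxypropan-2-yl]-2-oxo-4-[(1S)-1,3,3-trimethylcyclohexyl]cyclohex-3-en-1-yl}methyl formate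
Conditions: HF·pyridine, pyridine, THF, 0 → 23 °C
Reagents that add atoms: none
Why: Buffered fluoride cleaves the primary silyl ether under mildly acidic conditions that should leave the formate ester and the base-sensitive β-acyloxy ketone untouched.

Step 14
Reactants: 22 {(1S)-3-[(2R)-1-hydroxypropan-2-yl]-2-oxo-4-[(1S)-1,3,3-trimethylcyclohexyl]cyclohex-3-en-1-yl}methyl formate
Product: 23 (2R)-2-{(3S)-3-[(formyloxy)methyl]-2-oxo-6-[(1S)-1,3,3-trimethylcyclohexyl]cyclohex-1-en-1-yl}propanoic acid (target)
Conditions: TEMPO (20 mol%), PhI(OAc)2 (2.2 equiv), MeCN/H2O (1:1), 0 → 23 °C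
Reagents that add atoms: water, O
Why: Oxoammonium oxidation of the primary alcohol to the aldehyde, hydration and a second oxidation give the acid without added base, so the formate, the C6 centre and the α-methyl centre should survive.

**Compound list**

1 | 3-ethoxy-5,5-dimethylcyclohex-2-en-1-one | CCOC1=CC(=O)CC(C)(C)C1 | starting material
2 | ethynyltrimethylsilane | C#C[Si](C)(C)C | starting material
3 | lithium 3-ethoxy-5,5-dimethyl-1-[(trimethylsilyl)ethynyl]cyclohex-2-en-1-olate (not isolated) | CCOC1=CC(O[Li])(C#C[Si](C)(C)C)CC(C)(C)C1 | intermediate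
4 | 5,5-dimethyl-3-[(trimethylsilyl)ethynyl]cyclohex-2-en-1-one | C[Si](C)(C)C#CC1=CC(=O)CC(C)(C)C1 | intermediate
5 | (3R)-3,5,5-trimethyl-3-[(trimethylsilyl)ethynyl]cyclohexan-1-one | C[Si](C)(C)C#C[C@@]1(C)CC(=O)CC(C)(C)C1 | intermediate
6 | hydrazone of (3R)-3,5,5-trimethyl-3-[(trimethylsilyl)ethynyl]cyclohexan-1-one (not isolated) | C[Si](C)(C)C#C[C@@]1(C)CC(=NN)CC(C)(C)C1 | intermediate
7 | (1S)-1-ethynyl-1,3,3-trimethylcyclohexane | C#C[C@@]1(C)CCCC(C)(C)C1 | intermediate
8 | (2Z)-but-2-en-1-ol | C/C=C\CO | starting material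
9 | (2Z)-but-2-en-1-yl diethyl phosphate | C/C=C\COP(=O)(OCC)OCC | intermediate
10 | (1S)-1,3,3-trimethyl-1-[(3S)-3-methylpent-4-en-1-yn-1-yl]cyclohexane | C[C@@H](C=C)C#C[C@@]1(C)CCCC(C)(C)C1 | intermediate
11 | 3-{(2R)-4-[(1S)-1,3,3-trimethylcyclohexyl]but-3-yn-2-yl}-1,2,4-trioxolane (not isolated, mixture at the ring carbon) | C[C@@H](C1OCOO1)C#C[C@@]1(C)CCCC(C)(C)C1 | intermediate
12 | (2R)-2-methyl-4-[(1S)-1,3,3-trimethylcyclohexyl]but-3-yn-1-ol | C[C@@H](CO)C#C[C@@]1(C)CCCC(C)(C)C1 | intermediate
13 | tert-butyl(dimethyl){[(2R)-2-methyl-4-[(1S)-1,3,3-trimethylcyclohexyl]but-3-yn-1-yl]oxy}silane | C[C@@H](CO[Si](C)(C)C(C)(C)C)C#C[C@@]1(C)CCCC(C)(C)C1 | intermediate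
14 | 2-[(2R)-1-{[tert-butyl(dimethyl)silyl]oxy}propan-2-yl]-4,4-dichloro-3-[(1S)-1,3,3-trimethylcyclohexyl]cyclobut-2-en-1-one | C[C@@H](CO[Si](C)(C)C(C)(C)C)C1=C([C@@]2(C)CCCC(C)(C)C2)C(Cl)(Cl)C1=O | intermediate
15 | 2-[(2R)-1-{[tert-butyl(dimethyl)silyl]oxy}propan-2-yl]-3-[(1S)-1,3,3-trimethylcyclohexyl]cyclobut-2-en-1-one | C[C@@H](CO[Si](C)(C)C(C)(C)C)C1=C([C@@]2(C)CCCC(C)(C)C2)CC1=O | intermediate
16 | lithium 2-[(2R)-1-{[tert-butyl(dimethyl)silyl]oxy}propan-2-yl]-1-ethenyl-3-[(1S)-1,3,3-trimethylcyclohexyl]cyclobut-2-en-1-olate (not isolated, carbinol carbon unassigned) | C[C@@H](CO[Si](C)(C)C(C)(C)C)C1=C([C@@]2(C)CCCC(C)(C)C2)CC1(C=C)O[Li] | intermediate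
17 | lithium (3E)-4-[(2R)-1-{[tert-butyl(dimethyl)silyl]oxy}propan-2-yl]-5-[(1S)-1,3,3-trimethylcyclohexyl]hexa-1,3,5-trien-3-olate (not isolated, vinyl group cis to the dienyl carbon) | C[C@@H](CO[Si](C)(C)C(C)(C)C)/C(=C(\O[Li])C=C)C(=C)[C@@]1(C)CCCC(C)(C)C1 | intermediate
18 | lithium 3-[(2R)-1-{[tert-butyl(dimethyl)silyl]oxy}propan-2-yl]-4-[(1S)-1,3,3-trimethylcyclohexyl]cyclohexa-1,3-dien-2-olate (not isolated) | C[C@@H](CO[Si](C)(C)C(C)(C)C)C1=C([C@@]2(C)CCCC(C)(C)C2)CCC=C1O[Li] | intermediate
19 | tert-butyl(dimethyl){[(2R)-2-{6-[(trimethylsilyl)oxy]-2-[(1S)-1,3,3-trimethylcyclohexyl]cyclohexa-1,5-dien-1-yl}propyl]oxy}silane | C[C@@H](CO[Si](C)(C)C(C)(C)C)C1=C([C@@]2(C)CCCC(C)(C)C2)CCC=C1O[Si](C)(C)C | intermediate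
20 | (6S)-2-[(2R)-1-{[tert-butyl(dimethyl)silyl]oxy}propan-2-yl]-6-(hydroxymethyl)-3-[(1S)-1,3,3-trimethylcyclohexyl]cyclohex-2-en-1-one | C[C@@H](CO[Si](C)(C)C(C)(C)C)C1=C([C@@]2(C)CCCC(C)(C)C2)CC[C@@H](CO)C1=O | intermediate
21 | {(1S)-3-[(2R)-1-{[tert-butyl(dimethyl)silyl]oxy}propan-2-yl]-2-oxo-4-[(1S)-1,3,3-trimethylcyclohexyl]cyclohex-3-en-1-yl}methyl formate | C[C@@H](CO[Si](C)(C)C(C)(C)C)C1=C([C@@]2(C)CCCC(C)(C)C2)CC[C@@H](COC=O)C1=O | intermediate
22 | {(1S)-3-[(2R)-1-hydroxypropan-2-yl]-2-oxo-4-[(1S)-1,3,3-trimethylcyclohexyl]cyclohex-3-en-1-yl}methyl formate | C[C@@H](CO)C1=C([C@@]2(C)CCCC(C)(C)C2)CC[C@@H](COC=O)C1=O | intermediate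
23 | (2R)-2-{(3S)-3-[(formyloxy)methyl]-2-oxo-6-[(1S)-1,3,3-trimethylcyclohexyl]cyclohex-1-en-1-yl}propanoic acid | C[C@@H](C(=O)O)C1=C([C@@]2(C)CCCC(C)(C)C2)CC[C@@H](COC=O)C1=O | target

**Step count and risks**

Total step count: 14. Longest linear sequence: 13 steps (steps 1–3 and 5–14; step 4 is a one-step side branch).

Steps most likely to fail:

Step 10 (key step). The 6π closure may be slow because the neighbouring tert-alkyl and sec-alkyl groups twist the triene, so that protonation or oligomerisation of the open trienolate competes with ring closure. The fallback keeps the same C4–C5 electrocyclisation but adds a temporary acceptor group to the triene, the substitution pattern for which such closures are known to be especially easy. It sets out from 15. Addition of 1-(phenylsulfonyl)vinyllithium (from phenyl vinyl sulfone and LiN(i-Pr)2, THF, −95 °C), warming and acidic quench should give the β-keto sulfone 2-[(2R)-1-{[tert-butyl(dimethyl)silyl]oxy}propan-2-yl]-6-(phenylsulfonyl)-3-[(1S)-1,3,3-trimethylcyclohexyl]cyclohex-2-en-1-one F1. Reductive desulfonylation (SmI2, THF/MeOH, −78 °C) should give the enone 2-[(2R)-1-{[tert-butyl(dimethyl)silyl]oxy}propan-2-yl]-3-[(1S)-1,3,3-trimethylcyclohexyl]cyclohex-2-en-1-one F2. Kinetic α′-enolisation (LiN(i-Pr)2, THF, −78 °C; Me3SiCl) then returns to the route at 19.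

Step 11. Facial discrimination at C6 may be poor on this hindered cross-conjugated dienol silane, and protodesilylation in the aqueous Lewis-acid medium may outrun the aldol addition. The fallback replaces catalyst control by auxiliary control. It sets out from 19, which is hydrolysed (citric acid, THF/H2O) to the enone F2 described above. Condensation with (S)-1-amino-2-(methoxymethyl)pyrrolidine (TsOH cat., benzene, reflux) gives the SAMP hydrazone of F2 F3. Deprotonation (LiN(i-Pr)2, THF, −78 °C) and alkylation with benzyl chloromethyl ether at −100 °C give the C6-benzyloxymethylated SAMP hydrazone F4, with the new centre set by the auxiliary (the RAMP antipode would be used if the opposite sense were found). Two-phase cleavage with saturated aqueous oxalic acid/Et2O gives (6S)-6-[(benzyloxy)methyl]-2-[(2R)-1-{[tert-butyl(dimethyl)silyl]oxy}propan-2-yl]-3-[(1S)-1,3,3-trimethylcyclohexyl]cyclohex-2-en-1-one F5. Hydrogenolysis (H2, 10% Pd/C, EtOAc), which should spare the hindered tetrasubstituted enone, returns to the route at 20.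

Step 2. Addition may be slow and enantioface selection eroded, because every axial approach to the β-carbon of the 5,5-dimethyl enynone meets a syn-axial methyl group; 1,6-addition is a possible side path. The fallback makes the quaternary centre on an unhindered ring and turns the carbonyl carbon itself into the gem-dimethyl carbon. It sets out from 2. Lithiation and addition to commercial 3-ethoxycyclohex-2-en-1-one with acidic work-up give 3-[(trimethylsilyl)ethynyl]cyclohex-2-en-1-one F6, the substrate type with direct precedent for the copper/NHC Grignard addition. MeMgBr with the enantiomeric catalyst gives (3S)-3-methyl-3-[(trimethylsilyl)ethynyl]cyclohexan-1-one F7. Geminal dimethylation of the ketone (Me2TiCl2 from Me2Zn and TiCl4, CH2Cl2, −30 → 0 °C) gives trimethyl{[(1S)-1,3,3-trimethylcyclohexyl]ethynyl}silane F8. Desilylation (K2CO3, MeOH) returns to the route at 7.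

**Further compounds**

F1 | step 10 | 2-[(2R)-1-{[tert-butyl(dimethyl)silyl]oxy}propan-2-yl]-6-(phenylsulfonyl)-3-[(1S)-1,3,3-trimethylcyclohexyl]cyclohex-2-en-1-one (C6 unassigned) | C[C@@H](CO[Si](C)(C)C(C)(C)C)C1=C([C@@]2(C)CCCC(C)(C)C2)CCC(S(=O)(=O)c2ccccc2)C1=O
F2 | step 10 | 2-[(2R)-1-{[tert-butyl(dimethyl)silyl]oxy}propan-2-yl]-3-[(1S)-1,3,3-trimethylcyclohexyl]cyclohex-2-en-1-one | C[C@@H](CO[Si](C)(C)C(C)(C)C)C1=C([C@@]2(C)CCCC(C)(C)C2)CCCC1=O
F3 | step 11 | SAMP hydrazone of F2, N-[(2S)-2-(methoxymethyl)pyrrolidin-1-yl]imine at C1 | C[C@@H](CO[Si](C)(C)C(C)(C)C)C1=C([C@@]2(C)CCCC(C)(C)C2)CCCC1=NN1CCC[C@H]1COC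
F4 | step 11 | C6-[(benzyloxy)methyl] SAMP hydrazone (same spatial arrangement at C6 as in 20; descriptor 6R because the imine carbon ranks below the CH2O group) | C[C@@H](CO[Si](C)(C)C(C)(C)C)C1=C([C@@]2(C)CCCC(C)(C)C2)CC[C@@H](COCc2ccccc2)C1=NN1CCC[C@H]1COC
F5 | step 11 | (6S)-6-[(benzyloxy)methyl]-2-[(2R)-1-{[tert-butyl(dimethyl)silyl]oxy}propan-2-yl]-3-[(1S)-1,3,3-trimethylcyclohexyl]cyclohex-2-en-1-one | C[C@@H](CO[Si](C)(C)C(C)(C)C)C1=C([C@@]2(C)CCCC(C)(C)C2)CC[C@@H](COCc2ccccc2)C1=O
F6 | step 2 | 3-[(trimethylsilyl)ethynyl]cyclohex-2-en-1-one | C[Si](C)(C)C#CC1=CC(=O)CCC1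
F7 | step 2 | (3S)-3-methyl-3-[(trimethylsilyl)ethynyl]cyclohexan-1-one | C[Si](C)(C)C#C[C@@]1(C)CCCC(=O)C1
F8 | step 2 | trimethyl{[(1S)-1,3,3-trimethylcyclohexyl]ethynyl}silane | C[Si](C)(C)C#C[C@@]1(C)CCCC(C)(C)C1
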